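## Plan

1. Retrosynthesis: cut the C8 ester C–O bond and the C3–H and C8–H bonds (back to the 3,8-dione), then rejoin C3 and C8 as a tetrasubstituted alkene (ozonolysis transform), which folds the ten-membered ring into a 6/6 bicycle. Remove C13, the C1–C10 epoxide oxygen and the C12 lactone oxidation level, rearomatise (Birch transform), and cut the tetralin at C7–C8 (vinyl-epoxide Friedel–Crafts), C11=C12 (Wittig), C6=C7 (cross-metathesis) and C4–C5 (ketone allylation).
2. Enabling feature: the four carbons C9–C10(CH3)–C1–C2 bridge C8 and C3 just as the four non-fusion positions of a toluene ring bridge the two fusion carbons of a tetralin. The p-tolyl ring of 4'-methylacetophenone therefore becomes C1–C3 and C8–C10, and its fusion bond C3–C8 is the bond ozone cuts.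
3. Forward: the C4–C7/C11–C12 chain is built on the aryl ketone; the carbocyclic six-membered ring closes at C7–C8; Birch reduction; γ-lactone ring; epoxide ring; ozonolysis of C3=C8 releases the ten-membered ring; two ketone reductions, angeloylation and desilylation finish.
4. Stereochemistry: C4 from catalytic asymmetric allylboration; C6 and C7 from a Shi epoxidation and stereospecific anti opening of the epoxide; C1 and C10 from a second Shi epoxidation; C8 and C3 from (S)- and (R)-CBS reductions.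
5. Ozone hardly distinguishes a tetrasubstituted from a trisubstituted alkene, so the Birch-derived C1=C10 alkene is taken to the target's own epoxide before the cleavage; C3=C8 is then the only electron-rich alkene.

Key step: step 13

Remarks
- Locants C1–C13 are those of the target (C1 epoxide CH, C3 secondary carbinol, C4 methyl carbinol, C6 lactone O–CH, C7, C8 angelate carbinol, C10 methyl epoxide carbon, C11/C12 lactone carbons, C13 methylene) and are used for all intermediates. CIP descriptors in the names are those of each compound; the descriptor at C7 changes between R and S with its neighbours although the centre is not touched after step 6.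
- Assumption: the copper/(R,R)-i-Pr-DuPHOS allylboration is taken to give the S carbinol; if it gives the R carbinol, the (S,S) ligand is used.

## Route

Step 1
Reactants: 1 4'-methylacetophenone; 2 allylboronic acid pinacol ester
Product: 3 (2S)-2-(4-methylphenyl)pent-4-en-2-ol
Conditions: CuF2·2H2O (3 mol%), (R,R)-i-Pr-DuPHOS (6 mol%), La(Oi-Pr)3 (4.5 mol%), DMF, −40 °C
Reagents that add atoms: allylboronic acid pinacol ester 2, C=CCB1OC(C)(C)C(C)(C)O1
Why: Catalytic enantioselective allylboration of a ketone, in which the chiral bisphosphine–copper allyl species adds through a closed six-membered transition state to one face of the aryl methyl ketone and sets C4 as the S tertiary carbinol.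

Step 2
Reactants: 3 (2S)-2-(4-methylphenyl)pent-4-en-2-ol
Product: 4 triethyl{[(2S)-2-(4-methylphenyl)pent-4-en-2-yl]oxy}silane
Conditions: Et3SiOTf, 2,6-lutidine, CH2Cl2, −78 → 0 °C
Reagents that add atoms: triethylsilyl trifluoromethanesulfonate, CC[Si](CC)(CC)OS(=O)(=O)C(F)(F)F
Why: Silyl triflate silylation of a tertiary alcohol is standard and masks the hydroxyl that would otherwise open the epoxide of step 5 under acid.

Step 3
Reactants: 4 triethyl{[(2S)-2-(4-methylphenyl)pent-4-en-2-yl]oxy}silane; 5 (E)-but-2-enal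
Product: 6 (2E,5S)-5-(4-methylphenyl)-5-(triethylsilyloxy)hex-2-enal
Conditions: second-generation Hoveyda–Grubbs catalyst (H2IMes)Cl2Ru(=CH-2-(i-PrO)C6H4) (3 mol%), 5 (4 equiv), CH2Cl2, 40 °C
Reagents that add atoms: (E)-but-2-enal 5, C/C=C/C=O
Why: Olefin cross-metathesis of a terminal alkene with an electron-poor enal is E-selective and is driven by loss of propene, giving the E enal that carries C7 and C11.

Step 4
Reactants: 6 (2E,5S)-5-(4-methylphenyl)-5-(triethylsilyloxy)hex-2-enal
Product: 7 triethyl{[(2S,4E)-2-(4-methylphenyl)hepta-4,6-dien-2-yl]oxy}silane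
Conditions: Ph3PCH3Br, KN(SiMe3)2, THF, 0 °C; then 6, −78 → 0 °C
Reagents that add atoms: methyltriphenylphosphonium bromide, C[P+](c1ccccc1)(c1ccccc1)c1ccccc1.[Br-]
Why: Wittig methylenation of the enal by 1,2-addition of the unstabilised ylide adds C12 and leaves the E alkene untouched.

Step 5
Reactants: 7 triethyl{[(2S,4E)-2-(4-methylphenyl)hepta-4,6-dien-2-yl]oxy}silane
Product: 8 triethyl{[(2S)-1-[(2R,3R)-3-ethenyloxiran-2-yl]-2-(4-methylphenyl)propan-2-yl]oxy}silane
Conditions: D-fructose-derived Shi ketone (0.3 equiv), Oxone (2KHSO5·KHSO4·K2SO4), K2CO3, n-Bu4NHSO4, MeCN/CH2(OMe)2, aq. Na2B4O7/Na2EDTA buffer (pH 10.5), 0 °C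
Reagents that add atoms: potassium peroxymonosulfate, [K+].[O-]S(=O)(=O)OO
Why: Shi asymmetric epoxidation, in which the chiral dioxirane reacts through a spiro transition state at the electron-richer trans-disubstituted alkene of the diene rather than at the terminal vinyl group, and the D-fructose-derived ketone sets the (6R,7R) trans epoxide by reagent control.

Step 6
Reactants: 8 triethyl{[(2S)-1-[(2R,3R)-3-ethenyloxiran-2-yl]-2-(4-methylphenyl)propan-2-yl]oxy}silane
Product: 10 (1S,3R,4R)-4-ethenyl-1,6-dimethyl-1,2,3,4-tetrahydronaphthalene-1,3-diol, via silyl ether 9 (not isolated)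
Conditions: BF3·OEt2 (1.2 equiv), CH2Cl2, −78 °C; then n-Bu4NF (5 equiv), THF, −78 → 23 °C
Reagents that add atoms: none
Why: Intramolecular Friedel–Crafts alkylation by a vinyl epoxide, in which the Lewis acid opens the epoxide at the allylic carbon C7 and the ortho carbon C8 of the p-tolyl ring (both ortho positions are equivalent) attacks 6-endo anti to the leaving oxygen, so that C7 is inverted, C6 is untouched and the vinyl group ends trans to the C6 hydroxyl; fluoride then removes the silyl group in the same flask.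

Step 7
Reactants: 10 (1S,3R,4R)-4-ethenyl-1,6-dimethyl-1,2,3,4-tetrahydronaphthalene-1,3-diol
Product: 12 (1S,3R,4R)-4-(2-hydroxyethyl)-1,6-dimethyl-1,2,3,4-tetrahydronaphthalene-1,3-diol, via alkylborane 11 (not isolated)
Conditions: 9-BBN (3.5 equiv), THF, 0 → 23 °C; then NaOH (aq), H2O2, 0 °C
Reagents that add atoms: hydrogen peroxide, OO
Why: Hydroboration–oxidation with the bulky 9-BBN puts boron on the terminal carbon of the vinyl group, and oxidation with retention gives the primary C12 alcohol without touching a stereocentre.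

Step 8
Reactants: 12 (1S,3R,4R)-4-(2-hydroxyethyl)-1,6-dimethyl-1,2,3,4-tetrahydronaphthalene-1,3-diol
Product: 13 (1S,3R,4R)-4-(2-hydroxyethyl)-1,6-dimethyl-1,2,3,4,5,8-hexahydronaphthalene-1,3-diol
Conditions: n-BuLi (3.1 equiv), THF, −78 °C; then Li, NH3(l), t-BuOH, −78 → −33 °C; NH4Cl
Reagents that add atoms: none
Why: Birch reduction of the 1,2,4-trialkylbenzene protonates the unsubstituted C2 and C9, leaving the C3=C8 and C1=C10 alkenes, and pre-forming the lithium alkoxides protects the benzylic C4–O bond from hydrogenolysis.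

Step 9
Reactants: 13 (1S,3R,4R)-4-(2-hydroxyethyl)-1,6-dimethyl-1,2,3,4,5,8-hexahydronaphthalene-1,3-diol
Product: 16 (3aR,5S,9bR)-5-hydroxy-5,8-dimethyl-3a,4,5,6,9,9b-hexahydronaphtho[2,1-b]furan-2(1H)-one, via hydroxy aldehyde 14 (not isolated), via lactol 15 (not isolated)
Conditions: TEMPO (0.2 equiv), PhI(OAc)2 (2.5 equiv), CH2Cl2, 23 °C
Reagents that add atoms: none
Why: Nitroxyl-catalysed oxidation is selective for the primary alcohol, the aldehyde closes onto the C6 hydroxyl to the five-membered lactol, and further oxidation gives the trans-fused γ-lactone while the tertiary allylic alcohol stays untouched.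

Step 10
Reactants: 16 (3aR,5S,9bR)-5-hydroxy-5,8-dimethyl-3a,4,5,6,9,9b-hexahydronaphtho[2,1-b]furan-2(1H)-one
Product: 17 (3aR,5S,9bR)-5,8-dimethyl-5-(triethylsilyloxy)-3a,4,5,6,9,9b-hexahydronaphtho[2,1-b]furan-2(1H)-one
Conditions: Et3SiOTf, 2,6-lutidine, CH2Cl2, −78 → 0 °C
Reagents that add atoms: triethylsilyl trifluoromethanesulfonate, CC[Si](CC)(CC)OS(=O)(=O)C(F)(F)F
Why: Silyl triflate silylation of the tertiary allylic alcohol shields the C3=C8 alkene in step 11, hinders the later C3 ketone and keeps the C4 oxygen from opening the epoxide.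

Step 11
Reactants: 17 (3aR,5S,9bR)-5,8-dimethyl-5-(triethylsilyloxy)-3a,4,5,6,9,9b-hexahydronaphtho[2,1-b]furan-2(1H)-one
Product: 18 (3aR,5S,7R,8S,9bR)-7,8-epoxy-5,8-dimethyl-5-(triethylsilyloxy)-3a,4,5,6,7,8,9,9b-octahydronaphtho[2,1-b]furan-2(1H)-one (epoxide at C1–C10)
Conditions: D-fructose-derived Shi ketone (0.3 equiv), Oxone (2KHSO5·KHSO4·K2SO4, 1.2 equiv KHSO5), K2CO3, n-Bu4NHSO4, MeCN/CH2(OMe)2, aq. Na2B4O7/Na2EDTA buffer (pH 10.5), 0 °C
Reagents that add atoms: potassium peroxymonosulfate, [K+].[O-]S(=O)(=O)OO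
Why: Shi epoxidation, in which the bulky chiral dioxirane takes the exposed trisubstituted C1=C10 alkene rather than the C3=C8 alkene (flanked by the silyloxy-bearing quaternary C4 and inductively deactivated), and the D-fructose-derived ketone should give the (1R,10S) cis epoxide by reagent control, the facial sense known for 1-substituted cyclohexenes.

Step 12
Reactants: 18 (3aR,5S,7R,8S,9bR)-7,8-epoxy-5,8-dimethyl-5-(triethylsilyloxy)-3a,4,5,6,7,8,9,9b-octahydronaphtho[2,1-b]furan-2(1H)-one
Product: 21 (3aR,5S,7R,8S,9bS)-7,8-epoxy-5,8-dimethyl-1-methylidene-5-(triethylsilyloxy)-3a,4,5,6,7,8,9,9b-octahydronaphtho[2,1-b]furan-2(1H)-one, via Mannich base 19 (not isolated), via ammonium iodide 20 (not isolated)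
Conditions: LiN(i-Pr)2 (1.15 equiv), THF, −78 °C; CH2=NMe2+ I−, −78 → 23 °C; then MeI, THF/MeOH, 23 °C; then NaHCO3 (aq), CH2Cl2
Reagents that add atoms: Eschenmoser's salt (N,N-dimethylmethyleneiminium iodide), C=[N+](C)C.[I-]
Why: α-Methylenation of a lactone by a Mannich reaction and Hofmann-type elimination, in which the C11 lithium enolate is aminomethylated and N-methylation followed by mild base expels trimethylamine to the exocyclic alkene C13; no other carbonyl is present and the epoxide tolerates the amide base at −78 °C.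

Step 13
Reactants: 21 (3aR,5S,7R,8S,9bS)-7,8-epoxy-5,8-dimethyl-1-methylidene-5-(triethylsilyloxy)-3a,4,5,6,7,8,9,9b-octahydronaphtho[2,1-b]furan-2(1H)-one
Product: 24 (1R,4S,6R,7S,10S)-1,10-epoxy-3,8-dioxo-4-(triethylsilyloxy)germacr-11(13)-en-12,6-olide (cis epoxide), via primary ozonide 22 (not isolated), via methoxy hydroperoxide 23 (not isolated)
Conditions: O3 (1.05 equiv, standardised solution in CH2Cl2), CH2Cl2/MeOH (4:1), −78 °C; then Me2S, −78 → 0 °C; used crude
Reagents that add atoms: ozone, [O-][O+]=O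
Why: Ozone adds as a 1,3-dipole to the tetrasubstituted C3=C8 alkene to give the primary ozonide 22, which fragments (Criegee mechanism) to a ketone and a carbonyl oxide that methanol traps as the methoxy hydroperoxide 23, and dimethyl sulfide reduces this to the second ketone. The closest known reaction type is the ozonolytic cleavage of the ring-fusion alkene of Birch-derived hexahydronaphthalenes and octalins to cyclodecane-1,6-diones. No ring is closed: cutting the bond shared by the two six-membered rings turns their ten-carbon periphery C1–C10 into the ten-membered ring. No stereocentre is formed; C1, C4, C6, C7 and C10, all set on the rigid bicycle, are carried over, and the neutral, cold work-up protects C7 (α to the new C8 ketone) and the two β,γ-epoxy ketone units. The step needs chemoselectivity for C3=C8, which is secured because it is the only electron-rich alkene left: the trisubstituted alkene is already the epoxide and the α-methylene lactone is an electron-poor alkene that reacts far more slowly with electrophilic ozone, and the ozone is dosed as a standardised solution.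

Step 14
Reactants: 24 (1R,4S,6R,7S,10S)-1,10-epoxy-3,8-dioxo-4-(triethylsilyloxy)germacr-11(13)-en-12,6-olide
Product: 25 (1R,4S,6R,7R,8R,10S)-1,10-epoxy-8-hydroxy-3-oxo-4-(triethylsilyloxy)germacr-11(13)-en-12,6-olide
Conditions: (S)-2-methyl-CBS-oxazaborolidine (0.5 equiv), catecholborane (2 equiv), toluene/CH2Cl2, −78 °C; pH 7 buffer
Reagents that add atoms: none
Why: Corey–Bakshi–Shibata reduction, in which the (S)-oxazaborolidine distinguishes the branched C7 side from the C9 methylene and should give the 8R carbinol (the sense also expected from Felkin–Anh attack anti to the C7–C6 ring bond); the C8 ketone reacts at −78 °C while the neopentyl C3 ketone and the acrylate are left.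

Step 15
Reactants: 25 (1R,4S,6R,7R,8R,10S)-1,10-epoxy-8-hydroxy-3-oxo-4-(triethylsilyloxy)germacr-11(13)-en-12,6-olide
Product: 26 (1R,3S,4S,6R,7R,8R,10S)-1,10-epoxy-3,8-dihydroxy-4-(triethylsilyloxy)germacr-11(13)-en-12,6-olide
Conditions: (R)-2-methyl-CBS-oxazaborolidine (1 equiv), catecholborane (3 equiv), toluene, −40 → 0 °C; pH 7 buffer
Reagents that add atoms: none
Why: Corey–Bakshi–Shibata reduction with the enantiomeric catalyst, for which the fully substituted C4 is the large group and the C2 methylene the small one, so the (R)-oxazaborolidine should give the 3S carbinol, reinforced by polar Felkin–Anh attack anti to the C4–OSi bond.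

Step 16
Reactants: 26 (1R,3S,4S,6R,7R,8R,10S)-1,10-epoxy-3,8-dihydroxy-4-(triethylsilyloxy)germacr-11(13)-en-12,6-olide; 27 angelic acid
Product: 29 (1R,3S,4S,6R,7R,8R,10S)-8-angeloyloxy-1,10-epoxy-3-hydroxy-4-(triethylsilyloxy)germacr-11(13)-en-12,6-olide, via mixed anhydride 28 (not isolated)
Conditions: 27, 2,4,6-Cl3C6H2COCl, Et3N, toluene, 23 °C; then 26, 75 °C
Reagents that add atoms: angelic acid 27, C/C=C(/C)C(=O)O
Why: Yamaguchi-type esterification through the mixed anhydride, run without a nucleophilic amine catalyst, acylates the C8 hydroxyl with retention and without Z-to-E isomerisation of the angelate, while the neopentyl C3 hydroxyl next to the silyloxy quaternary carbon stays free.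

Step 17
Reactants: 29 (1R,3S,4S,6R,7R,8R,10S)-8-angeloyloxy-1,10-epoxy-3-hydroxy-4-(triethylsilyloxy)germacr-11(13)-en-12,6-olide
Product: 30 CNP0113954.1, (1R,3S,4S,6R,7S,8R,10S)-8-angeloyloxy-1,10-epoxy-3,4-dihydroxygermacr-11(13)-en-12,6-olide
Conditions: n-Bu4NF/AcOH (1:1), THF, 0 → 23 °C
Reagents that add atoms: none
Why: Fluoride cleaves the tertiary triethylsilyl ether, and buffering with acetic acid keeps the medium near neutral so that the epoxide, the angelate and the α-methylene lactone survive and the freed C4 hydroxyl does not open the epoxide.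

## Compound list

1 | 4'-methylacetophenone | CC(=O)c1ccc(C)cc1 | starting material
2 | allylboronic acid pinacol ester | C=CCB1OC(C)(C)C(C)(C)O1 | starting material
3 | (2S)-2-(4-methylphenyl)pent-4-en-2-ol | C=CC[C@](C)(O)c1ccc(C)cc1 | intermediate
4 | triethyl{[(2S)-2-(4-methylphenyl)pent-4-en-2-yl]oxy}silane | C=CC[C@](C)(O[Si](CC)(CC)CC)c1ccc(C)cc1 | intermediate
5 | (E)-but-2-enal (crotonaldehyde) | C/C=C/C=O | starting material
6 | (2E,5S)-5-(4-methylphenyl)-5-(triethylsilyloxy)hex-2-enal | O=C/C=C/C[C@](C)(O[Si](CC)(CC)CC)c1ccc(C)cc1 | intermediate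
7 | triethyl{[(2S,4E)-2-(4-methylphenyl)hepta-4,6-dien-2-yl]oxy}silane | C=C/C=C/C[C@](C)(O[Si](CC)(CC)CC)c1ccc(C)cc1 | intermediate
8 | triethyl{[(2S)-1-[(2R,3R)-3-ethenyloxiran-2-yl]-2-(4-methylphenyl)propan-2-yl]oxy}silane | C=C[C@H]1O[C@@H]1C[C@](C)(O[Si](CC)(CC)CC)c1ccc(C)cc1 | intermediate
9 | (1R,2R,4S)-1-ethenyl-4,7-dimethyl-4-(triethylsilyloxy)-1,2,3,4-tetrahydronaphthalen-2-ol | C=C[C@H]1[C@H](O)C[C@](C)(O[Si](CC)(CC)CC)c2ccc(C)cc21 | intermediate
10 | (1S,3R,4R)-4-ethenyl-1,6-dimethyl-1,2,3,4-tetrahydronaphthalene-1,3-diol | C=C[C@H]1[C@H](O)C[C@](C)(O)c2ccc(C)cc21 | intermediate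
11 | B-alkyl-9-borabicyclo[3.3.1]nonane of 10 (boron on the terminal carbon C12) | C1CC2CCCC(C1)B2CC[C@H]1[C@H](O)C[C@](C)(O)c2ccc(C)cc21 | intermediate
12 | (1S,3R,4R)-4-(2-hydroxyethyl)-1,6-dimethyl-1,2,3,4-tetrahydronaphthalene-1,3-diol | OCC[C@H]1[C@H](O)C[C@](C)(O)c2ccc(C)cc21 | intermediate
13 | (1S,3R,4R)-4-(2-hydroxyethyl)-1,6-dimethyl-1,2,3,4,5,8-hexahydronaphthalene-1,3-diol | OCC[C@H]1[C@H](O)C[C@](C)(O)C2=C1CC(C)=CC2 | intermediate
14 | 2-[(1R,2R,4S)-2,4-dihydroxy-4,7-dimethyl-1,2,3,4,5,8-hexahydronaphthalen-1-yl]acetaldehyde | O=CC[C@H]1[C@H](O)C[C@](C)(O)C2=C1CC(C)=CC2 | intermediate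
15 | (3aR,5S,9bR)-5,8-dimethyl-1,2,3a,4,5,6,9,9b-octahydronaphtho[2,1-b]furan-2,5-diol (lactol, both C12 epimers) | OC1C[C@H]2[C@@H](C[C@](C)(O)C3=C2CC(C)=CC3)O1 | intermediate
16 | (3aR,5S,9bR)-5-hydroxy-5,8-dimethyl-3a,4,5,6,9,9b-hexahydronaphtho[2,1-b]furan-2(1H)-one | O=C1C[C@H]2[C@@H](C[C@](C)(O)C3=C2CC(C)=CC3)O1 | intermediate
17 | (3aR,5S,9bR)-5,8-dimethyl-5-(triethylsilyloxy)-3a,4,5,6,9,9b-hexahydronaphtho[2,1-b]furan-2(1H)-one | O=C1C[C@H]2[C@@H](C[C@](C)(O[Si](CC)(CC)CC)C3=C2CC(C)=CC3)O1 | intermediate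
18 | (3aR,5S,7R,8S,9bR)-7,8-epoxy-5,8-dimethyl-5-(triethylsilyloxy)-3a,4,5,6,7,8,9,9b-octahydronaphtho[2,1-b]furan-2(1H)-one | O=C1C[C@H]2[C@@H](C[C@](C)(O[Si](CC)(CC)CC)C3=C2C[C@]4(C)O[C@@H]4C3)O1 | intermediate
19 | Mannich base of 18, dimethylaminomethyl group at C11 (either C11 epimer) | CN(C)CC1C(=O)O[C@@H]2C[C@](C)(O[Si](CC)(CC)CC)C3=C(C[C@]4(C)O[C@@H]4C3)[C@@H]12 | intermediate
20 | trimethylammoniomethyl lactone iodide from 19 | C[N+](C)(C)CC1C(=O)O[C@@H]2C[C@](C)(O[Si](CC)(CC)CC)C3=C(C[C@]4(C)O[C@@H]4C3)[C@@H]12.[I-] | intermediate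
21 | (3aR,5S,7R,8S,9bS)-7,8-epoxy-5,8-dimethyl-1-methylidene-5-(triethylsilyloxy)-3a,4,5,6,7,8,9,9b-octahydronaphtho[2,1-b]furan-2(1H)-one | C=C1C(=O)O[C@@H]2C[C@](C)(O[Si](CC)(CC)CC)C3=C(C[C@]4(C)O[C@@H]4C3)[C@@H]12 | intermediate
22 | primary ozonide of 21 (1,2,3-trioxolane across C3–C8) | C=C1C(=O)O[C@@H]2C[C@](C)(O[Si](CC)(CC)CC)C34OOOC3(C[C@]5(C)O[C@@H]5C4)[C@@H]12 | intermediate
23 | ring-opened methoxy hydroperoxide (C3 ketone, C8 bearing OMe and OOH) | C=C1C(=O)O[C@@H]2C[C@](C)(O[Si](CC)(CC)CC)C(=O)C[C@H]3O[C@@]3(C)CC(OC)(OO)[C@@H]12 | intermediate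
24 | (1R,4S,6R,7S,10S)-1,10-epoxy-3,8-dioxo-4-(triethylsilyloxy)germacr-11(13)-en-12,6-olide | C=C1C(=O)O[C@@H]2C[C@](C)(O[Si](CC)(CC)CC)C(=O)C[C@H]3O[C@@]3(C)CC(=O)[C@@H]12 | intermediate
25 | (1R,4S,6R,7R,8R,10S)-1,10-epoxy-8-hydroxy-3-oxo-4-(triethylsilyloxy)germacr-11(13)-en-12,6-olide | C=C1C(=O)O[C@@H]2C[C@](C)(O[Si](CC)(CC)CC)C(=O)C[C@H]3O[C@@]3(C)C[C@@H](O)[C@@H]12 | intermediate
26 | (1R,3S,4S,6R,7R,8R,10S)-1,10-epoxy-3,8-dihydroxy-4-(triethylsilyloxy)germacr-11(13)-en-12,6-olide | C=C1C(=O)O[C@@H]2C[C@](C)(O[Si](CC)(CC)CC)[C@@H](O)C[C@H]3O[C@@]3(C)C[C@@H](O)[C@@H]12 | intermediate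
27 | angelic acid, (Z)-2-methylbut-2-enoic acid | C/C=C(/C)C(=O)O | starting material
28 | angelic 2,4,6-trichlorobenzoic anhydride | C/C=C(/C)C(=O)OC(=O)c1c(Cl)cc(Cl)cc1Cl | intermediate
29 | (1R,3S,4S,6R,7R,8R,10S)-8-angeloyloxy-1,10-epoxy-3-hydroxy-4-(triethylsilyloxy)germacr-11(13)-en-12,6-olide | C=C1C(=O)O[C@@H]2C[C@](C)(O[Si](CC)(CC)CC)[C@@H](O)C[C@H]3O[C@@]3(C)C[C@@H](OC(=O)/C(C)=C\C)[C@@H]12 | intermediate
30 | CNP0113954.1, (1R,3S,4S,6R,7S,8R,10S)-8-angeloyloxy-1,10-epoxy-3,4-dihydroxygermacr-11(13)-en-12,6-olide | C=C1C(=O)O[C@@H]2C[C@](C)(O)[C@@H](O)C[C@H]3O[C@@]3(C)C[C@@H](OC(=O)/C(C)=C\C)[C@@H]12 | target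

## Count and risks

Total step count: 17. Longest linear sequence: 17 steps (from 1).

Steps most likely to fail:

**Step 6** – ionisation or elimination at the tertiary benzylic C4–O bond under the Lewis acid, or loss of stereospecificity through a free allylic cation. Fallback (anionic instead of cationic ring closure), setting out from 2 and returning at 10: allylboration of commercial 2'-bromo-4'-methylacetophenone F1 with 2 under the conditions of step 1 should give (2S)-2-(2-bromo-4-methylphenyl)pent-4-en-2-ol F2. With the tertiary hydroxyl left free, cross-metathesis with 5 gives (2E,5S)-5-(2-bromo-4-methylphenyl)-5-hydroxyhex-2-enal F3, Wittig methylenation gives (2S,4E)-2-(2-bromo-4-methylphenyl)hepta-4,6-dien-2-ol F4, and Shi epoxidation as in step 5 gives (2S)-2-(2-bromo-4-methylphenyl)-1-[(2R,3R)-3-ethenyloxiran-2-yl]propan-2-ol F5. n-BuLi (1 equiv) then t-BuLi (2 equiv) in THF at −78 °C generates the lithium alkoxide aryllithium F6, which opens the epoxide at the allylic carbon C7 with inversion (Parham-type cyclisation) and gives 10 on protonation.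

**Step 11** – competing epoxidation of the tetrasubstituted alkene or poor facial selectivity on the bicycle. Fallback (epoxide made after the ring cleavage under hydroxyl direction), setting out from 17 and returning at 26: 17 is methylenated as in step 12, via the Mannich base F7 and the ammonium iodide F8, to the triene lactone F9. Ozone (1.0 equiv as a standardised solution, CH2Cl2/MeOH, −78 °C; Me2S) cleaves C3=C8 via the primary ozonide F10 and the methoxy hydroperoxide F11 to the (1(10)Z)-3,8-dioxo lactone F12, accepting lower selectivity against the trisubstituted alkene and recycling unreacted F9. (S)-CBS and then (R)-CBS reduction as in steps 14 and 15 give the 8-hydroxy ketone F13 and the 3,8-diol F14. VO(acac)2/t-BuOOH in CH2Cl2 then epoxidises the Z alkene from the face of the two homoallylic hydroxyls at C3 and C8, both of which lie on the epoxide face of the target, to give 26.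

**Step 14** – hydride delivery to the wrong face of the C8 ketone if the conformational bias of the ten-membered ring overrides the catalyst. Fallback (C8 set by inversion at the acylation stage), setting out from 24 and returning at 29: NaBH4/CeCl3·7H2O in MeOH at −78 °C, following the substrate bias, is used to make the 8S alcohol F15 deliberately. (R)-CBS reduction of the C3 ketone as in step 15 gives the 8-epi diol F16. Mitsunobu esterification with angelic acid 27 (PPh3, DIAD, betaine pre-formed, THF, 0 °C) acylates the less hindered C8 hydroxyl with inversion and gives 29.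

## Further compounds

F1 | step 6 | 2'-bromo-4'-methylacetophenone | CC(=O)c1ccc(C)cc1Br
F2 | step 6 | (2S)-2-(2-bromo-4-methylphenyl)pent-4-en-2-ol | C=CC[C@](C)(O)c1ccc(C)cc1Br
F3 | step 6 | (2E,5S)-5-(2-bromo-4-methylphenyl)-5-hydroxyhex-2-enal | O=C/C=C/C[C@](C)(O)c1ccc(C)cc1Br
F4 | step 6 | (2S,4E)-2-(2-bromo-4-methylphenyl)hepta-4,6-dien-2-ol | C=C/C=C/C[C@](C)(O)c1ccc(C)cc1Br
F5 | step 6 | (2S)-2-(2-bromo-4-methylphenyl)-1-[(2R,3R)-3-ethenyloxiran-2-yl]propan-2-ol | C=C[C@H]1O[C@@H]1C[C@](C)(O)c1ccc(C)cc1Br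
F6 | step 6 | lithium alkoxide aryllithium from F5 | C=C[C@H]1O[C@@H]1C[C@](C)(O[Li])c1ccc(C)cc1[Li]
F7 | step 11 | Mannich base of 17, dimethylaminomethyl group at C11 | CN(C)CC1C(=O)O[C@@H]2C[C@](C)(O[Si](CC)(CC)CC)C3=C(CC(C)=CC3)[C@@H]12
F8 | step 11 | trimethylammoniomethyl lactone iodide from F7 | C[N+](C)(C)CC1C(=O)O[C@@H]2C[C@](C)(O[Si](CC)(CC)CC)C3=C(CC(C)=CC3)[C@@H]12.[I-]
F9 | step 11 | (3aR,5S,9bS)-5,8-dimethyl-1-methylidene-5-(triethylsilyloxy)-3a,4,5,6,9,9b-hexahydronaphtho[2,1-b]furan-2(1H)-one | C=C1C(=O)O[C@@H]2C[C@](C)(O[Si](CC)(CC)CC)C3=C(CC(C)=CC3)[C@@H]12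
F10 | step 11 | primary ozonide of F9 across C3–C8 | C=C1C(=O)O[C@@H]2C[C@](C)(O[Si](CC)(CC)CC)C34OOOC3(CC(C)=CC4)[C@@H]12
F11 | step 11 | ring-opened methoxy hydroperoxide (C3 ketone, C8 bearing OMe and OOH) | C=C1C(=O)O[C@@H]2C[C@](C)(O[Si](CC)(CC)CC)C(=O)C/C=C(C)\CC(OC)(OO)[C@@H]12
F12 | step 11 | (1(10)Z,4S,6R,7S)-3,8-dioxo-4-(triethylsilyloxy)germacra-1(10),11(13)-dien-12,6-olide | C=C1C(=O)O[C@@H]2C[C@](C)(O[Si](CC)(CC)CC)C(=O)C/C=C(C)\CC(=O)[C@@H]12
F13 | step 11 | (1(10)Z,4S,6R,7R,8R)-8-hydroxy-3-oxo-4-(triethylsilyloxy)germacra-1(10),11(13)-dien-12,6-olide | C=C1C(=O)O[C@@H]2C[C@](C)(O[Si](CC)(CC)CC)C(=O)C/C=C(C)\C[C@@H](O)[C@@H]12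
F14 | step 11 | (1(10)Z,3S,4S,6R,7R,8R)-3,8-dihydroxy-4-(triethylsilyloxy)germacra-1(10),11(13)-dien-12,6-olide | C=C1C(=O)O[C@@H]2C[C@](C)(O[Si](CC)(CC)CC)[C@@H](O)C/C=C(C)\C[C@@H](O)[C@@H]12
F15 | step 14 | 8-epimer of 25 (8S alcohol) | C=C1C(=O)O[C@@H]2C[C@](C)(O[Si](CC)(CC)CC)C(=O)C[C@H]3O[C@@]3(C)C[C@H](O)[C@@H]12
F16 | step 14 | 8-epimer of 26 (3S,8S diol) | C=C1C(=O)O[C@@H]2C[C@](C)(O[Si](CC)(CC)CC)[C@@H](O)C[C@H]3O[C@@]3(C)C[C@H](O)[C@@H]12
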